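common to all: starting material 0.044 M

| flask | reagent in the second phase | remark | time | volume of the second phase over the first |
|---|---|---|---|---|
| south-east | 0.044 M | the very flask that is asked about, followed so far |  |  |
| flask | 0.0440 M |  | 3.0 min | 2.0 |

south-east run (percent of the starting material charged)

| time / s | target / % | starting material / % |
|---|---|---|
| 10.0 | 15.4 | 81.5 |
| 15.0 | 22.1 | 75.3 |
| 25.0 | 30.9 | 60.9 |
| 40.0 | 46.0 | 49.1 |

(each reading ± 1 percentage point)

- in the second phase: reagent in the second phase; everything else is in the first
- charges count per volume of the first phase; a concentration in a rate is the amount of a species over the volume of its own phase; every rate counts per litre of the first phase
- reactions considered so far: starting material + reagent in the reaction phase -> target; reagent in the reaction phase <-> reagent in the second phase; reagent in the reaction phase + target -> over-reaction product; starting material <-> dormant form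
- the earlier runs hold the two phases in the same ratio of volumes as the flask asked about

* how much target there is at 3.0 min, in percent of the starting material charged
* the change that raises the amount of target at 3.0 min, in percent of the starting material charged most ("none" if none brings more than 2 percentage points) (winter / spring / none)
* amount of target at 3.0 min, in percent of the starting material charged, after spring

- winter: doubling the amount of reagent in the second phase, all else as stated
- spring: doubling the transfer coefficient of the reagent in the second phase, all else as stated

1. Each target formed takes one reagent, so a ceiling on the target can be counted before any rate is known. Reagent over starting material, as charged, comes to 100%. This ratio is the reagent ceiling C, the most target that the charged reagent can pay for, in percent of the starting material charged. Where less reagent than starting material is charged, the reagent is the limiting reagent.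

2. With C at 100%, the flask's starting material and reagent fall roughly in step. For a second-order reaction with equal charges, the reciprocal of S, the fraction of starting material left, climbs on a straight line in time. The south-east readings at 10.0 s and 40.0 s give a slope of 1.62 /min, a reading with its scatter. Carried on to 3.0 min, that line leaves S at 17.2%.

3. At 40.0 s, target made up 90.4% of the starting material consumed. The same share of the consumption reckoned for 3.0 min gives an estimate of 74.8% of target in the flask.

4. Winter lifts C to 200%, more than the 100% at which spring leaves it, so this reckoning picks winter.

5. The forecast parts from this reckoning: it gives 69%, less than the estimate of 74.8%, with 70.5% after spring and none as the best change, holding that “Reagent is only 1 equivalent, which caps the yield”.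

6. The flask gives 72.9% of target at 3.0 min, against the reckoned 74.8%, and 73.4% after spring. The best change is winter, which gains 5.7 percentage points, more than the 0.55 points that spring gains.

    starting material + reagent in the reaction phase → target (k = 110 /M/min)
    reagent in the reaction phase ⇌ reagent in the second phase, rate k2*([reagent in the reaction phase] - [reagent in the second phase]/K2) per volume of the first phase (partition coefficient = 0.980, kL = 14.0 /min)
    reagent in the reaction phase + target → over-reaction product (k = 5.10 /M/min)
    starting material ⇌ dormant form (K = 0.730, k = 0.120 /min)

In the flask at 3.00 min, target at 72.9% plus twice the over-reaction product at 3.99% has used 80.9% of the reagent, under C = 100%. The neighbour charged with 0.18 M of starting material has C = 24.4%. At 3.00 min it holds 24.1% of target, nearly all of its ceiling, and its reagent in the second phase is spent, at 0.00949% of its own charge. Its starting material stands at 57.0% and its dormant form at 18.8%.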